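The target is the tyrosol ester of hexatriacontanoic acid; its single ring, the para-disubstituted benzene, plays no part in chain assembly. The plan exploits the unbranched, stereocentre-free C2–C36 methylene chain: C16 is an anonymous CH2, so it can enter as carbon monoxide between a C1–C15 electrophile and a C17–C36 nucleophile. One light-assisted, palladium-catalysed carbonylative Suzuki–Miyaura coupling forms the C15–C16 and C16–C17 bonds and leaves a C16 ketone that is later reduced away. Its precursors are methyl 15-iodopentadecanoate, made from pentadecanolide, and B-eicosyl-9-borabicyclo[3.3.1]nonane, made from 1-eicosene; tyrosol is attached last through its primary hydroxyl.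

Key step: step 4

Remark on the chemistry: 9-borabicyclo[3.3.1]nonane is used as its commercial B–H-bridged dimer and is drawn as the monomer; carbon monoxide is numbered as a reactant because it supplies C16.

Step 1
Reactants: 1 pentadecanolide
Product: 2 methyl 15-hydroxypentadecanoate
Conditions: MeOH (solvent), H2SO4 (cat.), reflux; NaHCO3 before concentration
Reagents that add atoms: methanol, CO
Why: Acid-catalysed transesterification (Fischer-type methanolysis) of the unstrained 16-membered lactone is pushed to the open-chain hydroxy ester by the large excess of methanol.

Step 2
Reactants: 2 methyl 15-hydroxypentadecanoate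
Product: 3 methyl 15-iodopentadecanoate
Conditions: I2, PPh3, imidazole, CH2Cl2, 0 °C to rt, dark
Reagents that add atoms: iodine, II
Why: Appel-type iodination, in which the primary hydroxyl is activated as an alkoxyphosphonium ion and displaced by iodide in an SN2 step that leaves the remote methyl ester untouched.

Step 3
Reactants: 4 1-eicosene; 5 9-borabicyclo[3.3.1]nonane
Product: 6 B-eicosyl-9-borabicyclo[3.3.1]nonane (kept as a THF solution under argon and transferred as such)
Conditions: THF, 0 °C to rt, argon; slight excess of the alkene so that no B–H remains
Reagents that add atoms: none
Why: Hydroboration of a terminal alkene with 9-BBN places boron on the terminal carbon (anti-Markovnikov) with very high regioselectivity for steric reasons, giving the standard B-alkyl nucleophile for Suzuki–Miyaura coupling.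

Step 4
Reactants: 6 B-eicosyl-9-borabicyclo[3.3.1]nonane; 7 carbon monoxide; 3 methyl 15-iodopentadecanoate
Product: 8 methyl 16-oxohexatriacontanoate
Conditions: Pd(PPh3)4 (5 mol %), K3PO4 (3 equiv), CO (1 atm, balloon), degassed benzene/THF, tungsten lamp (hν), rt; aqueous work-up, recrystallisation
Reagents that add atoms: none
Why: Under visible light zerovalent palladium passes one electron to the primary C15–I bond, and the primary alkyl radical so formed takes up CO and recombines with the metal (or recombines and then inserts CO) to give an acyl(iodo) complex of divalent palladium carrying the new C15–C16 bond. Phosphate adds to the boron of 6 and the resulting borate hands over only its primary eicosyl group, since the secondary bridgehead B–C bonds of the bicyclic ligand transfer far more slowly; reductive elimination then forms C16–C17 and regenerates zerovalent palladium. The closest known reaction type is the carbonylative Suzuki–Miyaura cross-coupling of primary iodoalkanes with 9-alkyl-9-BBN reagents under one atmosphere of CO with irradiation, which delivers unsymmetrical dialkyl ketones. No ring is closed and no stereocentre is created, and the position of the ketone is fixed by where iodine and boron sit in the two partners. The selectivity needed is CO capture ahead of β-hydride elimination, hydrogen abstraction and direct alkyl–alkyl coupling, and it should be secured by the radical mode of activation of an unhindered primary iodide in a CO-saturated solution. The methyl ester at C1 lies fourteen methylenes away from the reacting carbon and is a spectator toward anhydrous K3PO4 and toward the trialkylborane.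

Step 5
Reactants: 8 methyl 16-oxohexatriacontanoate
Product: 12 hexatriacontanoic acid, via potassium 16-oxohexatriacontanoate 9 (not isolated), via potassium 16-hydrazinylidenehexatriacontanoate 10 (not isolated), via potassium hexatriacontanoate 11 (not isolated)
Conditions: KOH, diethylene glycol, 110 °C; N2H4·H2O, 130 °C; distil to 200 °C and hold; then aq. HCl, recrystallisation
Reagents that add atoms: potassium hydroxide, [K+].[OH-] (hydroxyl oxygen of the acid, potassium of 9–11); hydrazine hydrate, NN.O (its nitrogen sits only in intermediate 10 and leaves as N2)
Why: Huang-Minlon variant of the Wolff–Kishner reduction, with saponification placed before the hydrazine charge so that hydrazine meets only the ketone, after which the hydrazone anion loses N2 near 200 °C to leave the C16 methylene, the classical way to finish long-chain fatty acids from keto acids.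

Step 6
Reactants: 12 hexatriacontanoic acid; 13 tyrosol
Product: 14 2-(4-hydroxyphenyl)ethyl hexatriacontanoate
Conditions: Novozym 435 (immobilised Candida antarctica lipase B), 4 Å molecular sieves, toluene/2-methylbutan-2-ol, 70 °C; tyrosol in excess, removed by aqueous wash
Reagents that add atoms: none
Why: Lipase-catalysed esterification, in which the acyl-enzyme formed from the acid is transferred to the primary aliphatic hydroxyl of tyrosol while the phenolic hydroxyl is not accepted as a nucleophile, and the sieves remove the water that would reverse the reaction.

Compound list
1 | pentadecanolide (oxacyclohexadecan-2-one) | O=C1CCCCCCCCCCCCCCO1 | starting material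
2 | methyl 15-hydroxypentadecanoate | COC(=O)CCCCCCCCCCCCCCO | intermediate
3 | methyl 15-iodopentadecanoate | COC(=O)CCCCCCCCCCCCCCI | intermediate
4 | 1-eicosene | C=CCCCCCCCCCCCCCCCCCC | starting material
5 | 9-borabicyclo[3.3.1]nonane (9-BBN, drawn as monomer) | B1C2CCCC1CCC2 | starting material
6 | B-eicosyl-9-borabicyclo[3.3.1]nonane | CCCCCCCCCCCCCCCCCCCCB1C2CCCC1CCC2 | intermediate
7 | carbon monoxide | [C-]#[O+] | starting material
8 | methyl 16-oxohexatriacontanoate | CCCCCCCCCCCCCCCCCCCCC(=O)CCCCCCCCCCCCCCC(=O)OC | intermediate
9 | potassium 16-oxohexatriacontanoate | CCCCCCCCCCCCCCCCCCCCC(=O)CCCCCCCCCCCCCCC(=O)[O-].[K+] | intermediate (not isolated)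
10 | potassium 16-hydrazinylidenehexatriacontanoate | CCCCCCCCCCCCCCCCCCCCC(=NN)CCCCCCCCCCCCCCC(=O)[O-].[K+] | intermediate (not isolated)
11 | potassium hexatriacontanoate | CCCCCCCCCCCCCCCCCCCCCCCCCCCCCCCCCCCC(=O)[O-].[K+] | intermediate (not isolated)
12 | hexatriacontanoic acid | CCCCCCCCCCCCCCCCCCCCCCCCCCCCCCCCCCCC(=O)O | intermediate
13 | tyrosol, 2-(4-hydroxyphenyl)ethanol | OCCc1ccc(O)cc1 | starting material
14 | 2-(4-hydroxyphenyl)ethyl hexatriacontanoate | CCCCCCCCCCCCCCCCCCCCCCCCCCCCCCCCCCCC(=O)OCCc1ccc(O)cc1 | target

Total step count: 6
Longest linear sequence: 5 steps (steps 1, 2, 4, 5 and 6); step 3 is the one-step side branch.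

Steps most likely to fail

Step 4. The alkyl radical or alkylpalladium species may be diverted before it captures CO, through hydrogen abstraction, β-hydride elimination or transmetalation without insertion. Separately, the waxy product and the suspended K3PO4 may block light and stall turnover. The fallback gives up the carbonyl linchpin. It sets out from borane 6, which is coupled with purchased methyl 16-bromohexadecanoate (COC(=O)CCCCCCCCCCCCCCCBr) in a non-carbonylative alkyl–alkyl Suzuki–Miyaura reaction (Pd(OAc)2, PCy3, K3PO4·H2O, THF, rt). This joins C16 to C17 directly and should give methyl hexatriacontanoate F1, with no ketone to remove. Saponification of this ester (KOH, EtOH/toluene, reflux; then aq. HCl) returns to the route at hexatriacontanoic acid 12, ready for step 6.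

Step 6. Acyl-enzyme formation may be slow or incomplete, because a C36 acid dissolves sparingly and diffuses poorly into the immobilised enzyme, and residual water may hold the esterification at equilibrium. The fallback replaces enzymatic chemoselectivity by a protecting group. It sets out from acid 12, which undergoes Steglich esterification (EDC·HCl, DMAP, CH2Cl2/toluene, 40 °C) with commercial 2-(4-benzyloxyphenyl)ethanol (OCCc1ccc(OCc2ccccc2)cc1) to give 2-(4-benzyloxyphenyl)ethyl hexatriacontanoate F2. Hydrogenolysis of the benzyl ether (H2, 1 atm, Pd/C, THF/EtOAc, 40 °C) spares the non-benzylic phenethyl ester and comes back to the route at target 14.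

Step 5. Hydrazine may attack any ester that has survived saponification and form a hydrazide. The hydrazone may also condense with a second ketone to an azine, or the potassium soap may separate or foam in the glycol, so that deoxygenation stops short. The fallback avoids hydrazine and strong base at high temperature. It sets out from keto ester 8, which is hydrolysed (LiOH, THF/MeOH/H2O, 60 °C; then aq. HCl) to 16-oxohexatriacontanoic acid F3. Thioketalisation (ethane-1,2-dithiol, BF3·OEt2, CHCl3, 50 °C) should give 15-(2-eicosyl-1,3-dithiolan-2-yl)pentadecanoic acid F4. Mozingo desulfurisation (Raney Ni, EtOH/toluene, reflux) then comes back to the route at hexatriacontanoic acid 12.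

Further compounds
F1 | step 4 | methyl hexatriacontanoate | CCCCCCCCCCCCCCCCCCCCCCCCCCCCCCCCCCCC(=O)OC
F2 | step 6 | 2-(4-benzyloxyphenyl)ethyl hexatriacontanoate | CCCCCCCCCCCCCCCCCCCCCCCCCCCCCCCCCCCC(=O)OCCc1ccc(OCc2ccccc2)cc1
F3 | step 5 | 16-oxohexatriacontanoic acid | CCCCCCCCCCCCCCCCCCCCC(=O)CCCCCCCCCCCCCCC(=O)O
F4 | step 5 | 15-(2-eicosyl-1,3-dithiolan-2-yl)pentadecanoic acid | CCCCCCCCCCCCCCCCCCCCC1(CCCCCCCCCCCCCCC(=O)O)SCCS1
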